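The constants used here belong to no real substance; what happens was integrated by code.

**The vessel.** The vessel is closed, stirred and isothermal, and from flask to flask the partner charge goes from 0.0400 M to 0.300 M.

| flask | substrate | partner | transfer agent | protic impurity | initiator | time |
|---|---|---|---|---|---|---|
| south-east | 0.036 M | 0.0400 M | 3.60 mM | 3.60 mM | 1.2 mM | 2.5 d |
| east | 0.036 M | 0.0800 M | 3.60 mM | 3.60 mM | 1.2 mM | 2.5 d |
| north-west | 0.036 M | 0.150 M | 3.60 mM | 3.60 mM | 1.2 mM | 2.5 d |
| north-east | 0.036 M | 0.300 M | 3.60 mM | 3.60 mM | 1.2 mM | 2.5 d |

    initiator → 2 initiating radical (k1 = 5.7 × 10⁻⁶ s⁻¹)
    substrate + initiating radical → capped initiator + first chain carrier (k2 = 43000 M⁻¹ s⁻¹)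
    partner + first chain carrier → target + second chain carrier (k3 = 27000 M⁻¹ s⁻¹)
    substrate + second chain carrier → by-product + first chain carrier (k4 = 3400 M⁻¹ s⁻¹)
    transfer agent + first chain carrier → side product + idle radical (k5 = 16000 M⁻¹ s⁻¹)
    2 idle radical → ended radicals (k6 = 2.3 × 10⁷ M⁻¹ s⁻¹)
    2 first chain carrier → ended chains (k7 = 3 × 10⁸ M⁻¹ s⁻¹)
    partner + protic impurity → quenched reagent (k8 = 0.0064 M⁻¹ s⁻¹)
    partner → decomposition product (k9 = 1.5 × 10⁻⁸ s⁻¹)

- percentages count the substrate that a species holds: one ended chains counts as two
- two of one species on the left: rate k times its square, two consumed each time
- "hardly changes" means that all values lie within two and a half points (for a concentration: within two and a half percent of the largest)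
- run time (south-east): 2.5 d

* share of target in all that became target or side product for south-east, east, north-west, north-east, in this order
* how that number moves from the first to the last of them (rises all the way / hardly changes / falls all the way / falls, then rises / rises, then falls)

**Two numbers.** In south-east the initiator gives 1.70 mM of initiating radical in 2.5 d. Yet 36 mM of substrate waits, 21.2 for each radical. So for that substrate to go, one radical must turn over many substrates.

**Chain length.** Call the first chain carrier X. Partner sends X round the cycle, and the second chain carrier returns it from substrate. Transfer agent turns X into side product and idle radical, and the idle radical has no step back. The pairing of X takes 0.247% of the radical flow, far less than transfer takes, so you can let chains end at transfer agent.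

Define ν as the rate of the partner step over the rate of the transfer step. This ν is the kinetic chain length.

The impurity's half-life at the south-east partner charge is 0.752 h, far shorter than the run. So count usable partner as the charge less 3.60 mM. South-east then starts at ν = 17.1.

**The crossing.** Multiply ν by the radical supply and you get a chain budget. For south-east it is 29.0 mM, less than the substrate charge. Partner also falls 1.69 times faster, proportionally, than transfer agent, so ν sinks during the run. I therefore expect substrate left in south-east at the asked time.

East starts at 35.8, and its budget of 60.9 mM is more than the substrate charge. In east I expect substrate to be the limiting reagent.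

The share being made at a given moment is ν over one plus ν. At the start that gives 94.5% for south-east and 97.3% for east, rising with partner.

**The result.** The forecast gives 93.4%, 97%, 98.5% and 99.3%, rises all the way, and says: “The others exhaust substrate”. The simulation gives 93.4%, 97.0%, 98.5% and 99.3%, rises all the way.

**The flasks.** In south-east the partner step runs 14 times the transfer step at 0.769 d and 11 times at 2.50 d, both below the start value 17.1, and at 2.50 d partner stands at 30.9% of its charge and transfer agent at 52.9% of its own. In east at 2.50 d, target stands at 31.9 times side product, below the start value 35.8, and substrate stands at 0%.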